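**Retrosynthetic overview**

1. Ring names: A is the benzo ring, B is the furan ring (O1, C2, C3, C3a, C7a), and C is the 4-hydroxy-3-methoxyphenyl ring. The plan rests on C2 of ring B, a single carbon bonded only to O1, C3 and ring C, which can be brought in as a one-carbon ylide unit that already carries ring C.
2. The target is traced back through O-debenzylation, carbinol oxidation and ester reduction to a benzofuran diester. Its C3 ester is the latent formyl carbon and its C5 propanoate is the latent hydroxypropyl chain. Dehydrogenation links it to a trans-2,3-dihydrobenzofuran.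
3. The dihydrobenzofuran is cut at O1–C2 and C2–C3. This is a formal [4+1] of the four-atom unit O1–C7a–C3a–C3 (an ester-substituted ortho-quinone methide of ring A, released from an α-sulfonyl ester) with a benzylic dimethylsulfonium ylide.
4. The sulfone comes from methyl dihydroferulate, ethyl glyoxylate and sodium p-toluenesulfinate. The sulfonium salt comes from O-benzylvanillin and Me2S.
5. Ring order: rings A and C are bought. Ring B is the only ring made, closed in the annulation and aromatised one step later.

Key step: step 6

Remark on the chemistry: the target has no stereocentre, so every chiral intermediate is carried as a racemate, and the SMILES of the dihydrobenzofuran shows one enantiomer of the trans pair.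
Remark on the salt: a para-alkoxybenzyl sulfonium ion is dealkylated by halide, so it is made and used as the tetrafluoroborate.
Remark on the endgame: the benzyl ether is kept through the MnO2 oxidation and removed last. A free 4-hydroxyaryl group conjugated with the benzofuran is itself oxidisable by MnO2, and the C3 carbinol is open to hydrogenolysis on palladium.

**Route**

Step 1
Reactants: 1 methyl 3-(4-hydroxy-3-methoxyphenyl)propanoate; 2 ethyl glyoxylate (freshly cracked monomer)
Product: 3 racemic ethyl 2-hydroxy-2-[2-hydroxy-3-methoxy-5-(3-methoxy-3-oxopropyl)phenyl]acetate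
Conditions: TiCl4 (2 equiv), CH2Cl2, −30 → 0 °C; aq NH4Cl
Reagents that add atoms: none
Why: Ortho-specific, titanium-templated Friedel–Crafts hydroxyalkylation of a phenol, in which the metal bound to the phenolic oxygen also binds the aldehyde and delivers it to the only free position ortho to that oxygen (para is blocked by the side chain), the new carbinol centre forming as a racemate.

Step 2
Reactants: 3 racemic ethyl 2-hydroxy-2-[2-hydroxy-3-methoxy-5-(3-methoxy-3-oxopropyl)phenyl]acetate; 4 sodium 4-methylbenzenesulfinate
Product: 5 racemic ethyl 2-[2-hydroxy-3-methoxy-5-(3-methoxy-3-oxopropyl)phenyl]-2-(4-methylphenylsulfonyl)acetate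
Conditions: 4 (3 equiv), CF3CO2H, CH2Cl2, 0 °C → rt
Reagents that add atoms: none
Why: Acid-promoted SN1-type substitution, the usual entry to 2-(1-sulfonylalkyl)phenols, in which the ortho-hydroxyl group stabilises the benzylic cation enough to offset the neighbouring ester (as in the ready acid substitution of hydroxymandelates) and the soft sulfur of the sulfinic acid captures it to give the thermodynamically preferred sulfone as a racemate.

Step 3
Reactants: 6 4-benzyloxy-3-methoxybenzaldehyde
Product: 7 (4-benzyloxy-3-methoxyphenyl)methanol
Conditions: NaBH4, MeOH, 0 °C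
Reagents that add atoms: none
Why: Borohydride reduction of an aromatic aldehyde, which leaves both aryl ethers untouched.

Step 4
Reactants: 7 (4-benzyloxy-3-methoxyphenyl)methanol
Product: 8 4-benzyloxy-3-methoxybenzyl bromide
Conditions: PBr3 (0.4 equiv), Et2O, 0 °C; used at once
Reagents that add atoms: phosphorus tribromide, BrP(Br)Br
Why: Bromination of a primary benzylic alcohol with PBr3 by way of its phosphite ester and SN2 attack of bromide, which is fast at 0 °C for this electron-rich system and spares the aryl benzyl ether.

Step 5
Reactants: 8 4-benzyloxy-3-methoxybenzyl bromide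
Product: 9 (4-benzyloxy-3-methoxybenzyl)dimethylsulfonium tetrafluoroborate
Conditions: Me2S (3 equiv), AgBF4 (1 equiv), acetone, 0 °C → rt, dark
Reagents that add atoms: dimethyl sulfide, CSC; silver tetrafluoroborate, [Ag+].F[B-](F)(F)F
Why: S-Alkylation of a dialkyl sulfide (sulfonium salt formation) made irreversible by precipitation of AgBr, so that the labile para-alkoxybenzyl sulfonium ion is paired with an anion that cannot dealkylate it.

Step 6
Reactants: 5 racemic ethyl 2-[2-hydroxy-3-methoxy-5-(3-methoxy-3-oxopropyl)phenyl]-2-(4-methylphenylsulfonyl)acetate; 9 (4-benzyloxy-3-methoxybenzyl)dimethylsulfonium tetrafluoroborate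
Product: 13 racemic trans (2R*,3R*) ethyl 2-(4-benzyloxy-3-methoxyphenyl)-7-methoxy-5-(3-methoxy-3-oxopropyl)-2,3-dihydrobenzofuran-3-carboxylate, via ortho-quinone methide 10 (not isolated), via benzylic sulfonium ylide 11 (not isolated), via phenoxide-sulfonium betaine 12 (not isolated)
Conditions: 9 (2 equiv), Cs2CO3 (4 equiv), MeCN, 0 °C → rt, 5 added slowly
Reagents that add atoms: none
Why: Cs2CO3 takes the phenol proton of 5 and the phenoxide expels p-toluenesulfinate by 1,4-elimination to give the ester-substituted ortho-quinone methide 10, while the same base reversibly deprotonates salt 9 at its benzylic CH2 to ylide 11. The ylide carbon adds to the exocyclic methide carbon of 10 (C2–C3 bond), ring A regains aromaticity in betaine 12, and its phenoxide oxygen then displaces Me2S from the carbon just attached (O1–C2 bond), so ring B closes in the 5-exo-tet mode. The closest known reaction is the formal [4+1] annulation of sulfur ylides with ortho-quinone methides set free by carbonate bases from 2-(1-sulfonylalkyl)phenols, and sulfinate loss from a carbon that also bears an ester has its parallel in the base-induced conversion of N-acyl α-tosylglycine esters into iminoacetates. C2 and C3 are controlled only relative to each other: displacement runs through the betaine conformer that holds ring C and the ester on opposite faces of the forming ring, and the acidic C3–H allows any cis ester to equilibrate under the carbonate, so the racemic trans isomer is expected (both centres vanish in step 7). The selectivity needed is carbon–carbon bond formation at the methide before any benzyl or methyl transfer from 9 to the anions of 5, and closure of 12 before β-elimination of Me2S; the methide carbon activated by both the ring carbonyl and the ester, the non-nucleophilic BF4 counter-ion, the polar solvent and the slow addition of 5 to excess 9 serve the first, and the intramolecular attack on a para-alkoxybenzylic sulfonium carbon serves the second. Deprotonation of the more acidic C–H between the sulfonyl and ester groups also occurs, but that carbanion cannot lose sulfinate and acts only as a reversible store of the phenoxide.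

Step 7
Reactants: 13 racemic trans ethyl 2-(4-benzyloxy-3-methoxyphenyl)-7-methoxy-5-(3-methoxy-3-oxopropyl)-2,3-dihydrobenzofuran-3-carboxylate
Product: 14 ethyl 2-(4-benzyloxy-3-methoxyphenyl)-7-methoxy-5-(3-methoxy-3-oxopropyl)benzofuran-3-carboxylate
Conditions: DDQ (1.5 equiv), 1,4-dioxane, 90 °C
Reagents that add atoms: none
Why: DDQ dehydrogenation of a 2-aryl-2,3-dihydrobenzofuran, in which hydride abstraction from C2–H (activated by O1 and by the para-alkoxyaryl ring C) followed by loss of the acidic C3–H gives the aromatic ring B and removes both stereocentres, while the plain benzyl ether and the less activated side-chain CH2 react more slowly.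

Step 8
Reactants: 14 ethyl 2-(4-benzyloxy-3-methoxyphenyl)-7-methoxy-5-(3-methoxy-3-oxopropyl)benzofuran-3-carboxylate
Product: 15 3-[2-(4-benzyloxy-3-methoxyphenyl)-3-(hydroxymethyl)-7-methoxybenzofuran-5-yl]propan-1-ol
Conditions: LiAlH4 (2.5 equiv), THF, 0 °C → rt; H2O/aq NaOH work-up
Reagents that add atoms: none
Why: Exhaustive LiAlH4 reduction of both esters to primary alcohols, with the benzofuran and the aryl ethers inert to hydride and a basic work-up protecting the acid-sensitive C3 carbinol.

Step 9
Reactants: 15 3-[2-(4-benzyloxy-3-methoxyphenyl)-3-(hydroxymethyl)-7-methoxybenzofuran-5-yl]propan-1-ol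
Product: 16 2-(4-benzyloxy-3-methoxyphenyl)-5-(3-hydroxypropyl)-7-methoxybenzofuran-3-carbaldehyde
Conditions: activated MnO2 (excess), CH2Cl2, rt
Reagents that add atoms: none
Why: Chemoselective MnO2 oxidation, which takes only the benzofuran-3-yl (benzylic-type) carbinol to the aldehyde, leaves the saturated primary alcohol alone, and meets no free phenol because ring C is still benzylated.

Step 10
Reactants: 16 2-(4-benzyloxy-3-methoxyphenyl)-5-(3-hydroxypropyl)-7-methoxybenzofuran-3-carbaldehyde
Product: 17 2-(4-hydroxy-3-methoxyphenyl)-5-(3-hydroxypropyl)-7-methoxybenzofuran-3-carbaldehyde (target)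
Conditions: H2 (1 atm), Pd/C (10 wt %), EtOAc, rt, stopped when 16 is consumed
Reagents that add atoms: none
Why: Catalytic hydrogenolysis of an aryl benzyl ether, which is faster than reduction of the formyl group because that group is a vinylogous ester deactivated by donation from O1 through C2=C3.

**Compound list**

1 | methyl 3-(4-hydroxy-3-methoxyphenyl)propanoate (methyl dihydroferulate) | COC(=O)CCc1ccc(O)c(OC)c1 | starting material
2 | ethyl glyoxylate | CCOC(=O)C=O | starting material
3 | racemic ethyl 2-hydroxy-2-[2-hydroxy-3-methoxy-5-(3-methoxy-3-oxopropyl)phenyl]acetate | CCOC(=O)C(O)c1cc(CCC(=O)OC)cc(OC)c1O | intermediate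
4 | sodium 4-methylbenzenesulfinate | Cc1ccc(S(=O)[O-])cc1.[Na+] | starting material
5 | racemic ethyl 2-[2-hydroxy-3-methoxy-5-(3-methoxy-3-oxopropyl)phenyl]-2-(4-methylphenylsulfonyl)acetate | CCOC(=O)C(c1cc(CCC(=O)OC)cc(OC)c1O)S(=O)(=O)c1ccc(C)cc1 | intermediate
6 | 4-benzyloxy-3-methoxybenzaldehyde (O-benzylvanillin) | COc1cc(C=O)ccc1OCc1ccccc1 | starting material
7 | (4-benzyloxy-3-methoxyphenyl)methanol | COc1cc(CO)ccc1OCc1ccccc1 | intermediate
8 | 4-benzyloxy-3-methoxybenzyl bromide | COc1cc(CBr)ccc1OCc1ccccc1 | intermediate
9 | (4-benzyloxy-3-methoxybenzyl)dimethylsulfonium tetrafluoroborate | C[S+](C)Cc1ccc(OCc2ccccc2)c(OC)c1.F[B-](F)(F)F | intermediate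
10 | ortho-quinone methide formed in the flask: ethyl (E)-2-[5-methoxy-3-(3-methoxy-3-oxopropyl)-6-oxocyclohexa-2,4-dien-1-ylidene]acetate | CCOC(=O)/C=C1\C=C(CCC(=O)OC)C=C(OC)C1=O | intermediate
11 | benzylic ylide formed in the flask: (4-benzyloxy-3-methoxyphenyl)(dimethylsulfonio)methanide | C[S+](C)[CH-]c1ccc(OCc2ccccc2)c(OC)c1 | intermediate
12 | betaine formed in the flask (diastereomer mixture, no configuration assigned): 2-[1-(4-benzyloxy-3-methoxyphenyl)-1-(dimethylsulfonio)-3-ethoxy-3-oxopropan-2-yl]-6-methoxy-4-(3-methoxy-3-oxopropyl)phenolate | CCOC(=O)C(C([S+](C)C)c1ccc(OCc2ccccc2)c(OC)c1)c1cc(CCC(=O)OC)cc(OC)c1[O-] | intermediate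
13 | racemic trans (2R*,3R*) ethyl 2-(4-benzyloxy-3-methoxyphenyl)-7-methoxy-5-(3-methoxy-3-oxopropyl)-2,3-dihydrobenzofuran-3-carboxylate | COC(=O)CCc1cc(OC)c2O[C@@H](c3ccc(OCc4ccccc4)c(OC)c3)[C@H](C(=O)OCC)c2c1 | intermediate
14 | ethyl 2-(4-benzyloxy-3-methoxyphenyl)-7-methoxy-5-(3-methoxy-3-oxopropyl)benzofuran-3-carboxylate | CCOC(=O)c1c(-c2ccc(OCc3ccccc3)c(OC)c2)oc2c(OC)cc(CCC(=O)OC)cc12 | intermediate
15 | 3-[2-(4-benzyloxy-3-methoxyphenyl)-3-(hydroxymethyl)-7-methoxybenzofuran-5-yl]propan-1-ol | OCc1c(-c2ccc(OCc3ccccc3)c(OC)c2)oc2c(OC)cc(CCCO)cc12 | intermediate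
16 | 2-(4-benzyloxy-3-methoxyphenyl)-5-(3-hydroxypropyl)-7-methoxybenzofuran-3-carbaldehyde | O=Cc1c(-c2ccc(OCc3ccccc3)c(OC)c2)oc2c(OC)cc(CCCO)cc12 | intermediate
17 | 2-(4-hydroxy-3-methoxyphenyl)-5-(3-hydroxypropyl)-7-methoxybenzofuran-3-carbaldehyde | COc1cc(-c2oc3c(OC)cc(CCCO)cc3c2C=O)ccc1O | target

**Step count**

Total step count: 10.
Longest linear sequence: 8 (steps 3, 4, 5, 6, 7, 8, 9 and 10, from 6).

**Steps most likely to fail**

First, step 6. Four things may go wrong:
- Sulfinate loss may stall because the carbon acid between sulfone and ester is deprotonated in preference to the phenol.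
- Benzyl or methyl transfer from the sulfonium salt to the phenoxide or the carbanion may overtake ylide addition.
- The ylide may be lost by Sommelet–Hauser rearrangement.
- The adduct may lose Me2S by β-elimination instead of closing.

The fallback sets out from 3 (together with bromide 8) and comes back at 13. It closes ring B by forming C2–C3 through an intramolecular carbenoid C–H insertion, which is known chemistry for 2-aryl-2,3-dihydrobenzofuran-3-carboxylates. The phenol of 3 is alkylated with 8 (K2CO3, acetone) to give the O-arylmethyl mandelate F1. Dess–Martin periodinane oxidises its carbinol to the α-keto ester F2. Condensation with TsNHNH2 gives the tosylhydrazone F3, and DBU under Bamford–Stevens conditions releases the aryldiazoacetate F4. Rh2(OAc)4 in CH2Cl2 then inserts the carbenoid into the O–CH2–aryl C–H bond (1,5-insertion), which should give mainly the cis dihydrobenzofuran F5. DBU epimerises its C3 to the trans ester 13.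

Second, step 2. Ionisation next to the ester may be slow. The acid may then drive lactonisation of the phenol onto the ethyl ester, Friedel–Crafts self-condensation, or disproportionation of the sulfinic acid.

The fallback sets out from 3 and comes back at 5. It replaces the cationic substitution by activation and SN2 displacement. SOCl2 with catalytic DMF in CH2Cl2 at 0 °C converts the carbinol into the α-chloro ester F6. This is taken without storage into DMF with 4 at rt, where S-alkylation of the sulfinate at the α-halo ester carbon gives sulfone 5.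

Third, step 7. Hydride abstraction from the O-benzylated substrate may need temperatures at which the side-chain benzylic CH2 or the benzyl ether is also oxidised.

The fallback sets out from 13 and comes back at 14. It uses the much easier phenol-assisted dehydrogenation known for dihydrobenzofuran neolignans. Hydrogenolysis (H2, Pd/C, EtOAc) gives the free phenol F7. DDQ in dioxane at rt removes hydride from C2 with the help of the para-hydroxyl group, and loss of the C3 proton gives the phenolic benzofuran F8. Williamson benzylation (benzyl bromide, K2CO3, acetone) then restores 14.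

**Further compounds**

F1 | step 6 | racemic ethyl 2-{2-[(4-benzyloxy-3-methoxyphenyl)methoxy]-3-methoxy-5-(3-methoxy-3-oxopropyl)phenyl}-2-hydroxyacetate | CCOC(=O)C(O)c1cc(CCC(=O)OC)cc(OC)c1OCc1ccc(OCc2ccccc2)c(OC)c1
F2 | step 6 | ethyl 2-{2-[(4-benzyloxy-3-methoxyphenyl)methoxy]-3-methoxy-5-(3-methoxy-3-oxopropyl)phenyl}-2-oxoacetate | CCOC(=O)C(=O)c1cc(CCC(=O)OC)cc(OC)c1OCc1ccc(OCc2ccccc2)c(OC)c1
F3 | step 6 | tosylhydrazone of F2 (E/Z mixture) | CCOC(=O)C(=NNS(=O)(=O)c1ccc(C)cc1)c1cc(CCC(=O)OC)cc(OC)c1OCc1ccc(OCc2ccccc2)c(OC)c1
F4 | step 6 | ethyl 2-diazo-2-{2-[(4-benzyloxy-3-methoxyphenyl)methoxy]-3-methoxy-5-(3-methoxy-3-oxopropyl)phenyl}acetate | CCOC(=O)C(=[N+]=[N-])c1cc(CCC(=O)OC)cc(OC)c1OCc1ccc(OCc2ccccc2)c(OC)c1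
F5 | step 6 | racemic cis (2R*,3S*) ethyl 2-(4-benzyloxy-3-methoxyphenyl)-7-methoxy-5-(3-methoxy-3-oxopropyl)-2,3-dihydrobenzofuran-3-carboxylate | COC(=O)CCc1cc(OC)c2O[C@@H](c3ccc(OCc4ccccc4)c(OC)c3)[C@@H](C(=O)OCC)c2c1
F6 | step 2 | racemic ethyl 2-chloro-2-[2-hydroxy-3-methoxy-5-(3-methoxy-3-oxopropyl)phenyl]acetate | CCOC(=O)C(Cl)c1cc(CCC(=O)OC)cc(OC)c1O
F7 | step 7 | racemic trans ethyl 2-(4-hydroxy-3-methoxyphenyl)-7-methoxy-5-(3-methoxy-3-oxopropyl)-2,3-dihydrobenzofuran-3-carboxylate | COC(=O)CCc1cc(OC)c2O[C@@H](c3ccc(O)c(OC)c3)[C@H](C(=O)OCC)c2c1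
F8 | step 7 | ethyl 2-(4-hydroxy-3-methoxyphenyl)-7-methoxy-5-(3-methoxy-3-oxopropyl)benzofuran-3-carboxylate | CCOC(=O)c1c(-c2ccc(O)c(OC)c2)oc2c(OC)cc(CCC(=O)OC)cc12
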